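**Assumption:** the target is handled as the drawn 4-hydroxy enol tautomer of a 3-acyl-oxane-2,4-dione; primed locants (C1'–C12') count along the side chain from the ring-bound ketone carbon.

## Retrosynthetic overview

1. Target ⇒ its tert-butyl ester ⇒ side-chain acid + (R)-6-methyloxane-2,4-dione, joined at C3–C1' by O-acylation and O→C acyl shift.
2. Side-chain acid ⇒ C7'–C8' bond (key step): nickel-catalysed stereoconvergent radical alkenylation of a C2-epimeric α-bromo tert-butyl ester with an (E)-alkenylzirconium made in situ from a terminal alkynoic acid. This joins the two halves, sets C8' and fixes the E alkene.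
3. Alkynoic acid ⇒ 4-methylcyclohexanone (enantioselective deprotonation, ozonolysis, one-carbon alkyne homologation). Bromo ester ⇒ acetic acid + (S)-1-bromo-2-methylbutane.
4. Ring order: the only ring, the dihydropyranone, is closed first (crossed Claisen, lactonisation) and attached to the chain in the last step.

## Route

Step 1
Reactants: 1 methyl (R)-3-hydroxybutanoate; 2 tert-butyl acetate
Product: 3 tert-butyl (R)-5-hydroxy-3-oxohexanoate
Conditions: LiN(iPr)2 (3.4 equiv), 2 (3.3 equiv), THF, −78 °C; add 1; −78 → −20 °C, 3 h; 1 M HCl quench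
Reagents that add atoms: none
Why: Crossed Claisen condensation: the lithium enolate of tert-butyl acetate (slow to self-condense) acylates on the methyl ester of the alkoxide of 1, and the carbinol stereocentre is not touched.

Step 2
Reactants: 3 tert-butyl (R)-5-hydroxy-3-oxohexanoate
Product: 5 (R)-6-methyloxane-2,4-dione, via hydroxy keto acid 4 (not isolated)
Conditions: TFA/CH2Cl2 (1:3), rt, 4 h
Reagents that add atoms: none
Why: Acidolysis of the tert-butyl ester (loss of isobutene) followed by acid-catalysed 6-exo lactonisation of the δ-hydroxy acid, which outruns decarboxylation; C6 is carried over unchanged.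

Step 3
Reactants: 6 4-methylcyclohexanone
Product: 7 trimethyl{[(4R)-4-methylcyclohex-1-en-1-yl]oxy}silane
Conditions: LiN[(S)-CH(CH3)Ph]2·LiCl (1.2 equiv), TMSCl (5 equiv, internal quench), THF, −100 → −78 °C
Reagents that add atoms: chlorotrimethylsilane, C[Si](C)(C)Cl
Why: Enantioselective deprotonation (chiral lithium amide desymmetrisation): the C2-symmetric amide removes one of the two enantiotopic axial α-protons and TMSCl traps the enolate at once, so the double-bond position fixes the later C4' centre as R (about 90% ee expected; the base antipode is chosen by analogy with the 4-tert-butyl series, from memory, and must be confirmed by rotation).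

Step 4
Reactants: 7 trimethyl{[(4R)-4-methylcyclohex-1-en-1-yl]oxy}silane
Product: 10 (R)-4-methyl-6-oxohexanoic acid, via methoxy hydroperoxide 8 (not isolated), via silyl ester aldehyde 9 (not isolated)
Conditions: O3, CH2Cl2/MeOH (4:1), −78 °C; Me2S (5 equiv), −78 °C → rt; aqueous work-up (pH 3)
Reagents that add atoms: ozone, [O-][O+]=O (methanol, CO, appears only in 8)
Why: Ozonolysis of the electron-rich enol ether: the silyloxy carbon becomes the carboxyl group (C1') and the other alkene carbon the aldehyde (C6'); the stereocentre is β to the aldehyde and cannot epimerise.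

Step 5
Reactants: 10 (R)-4-methyl-6-oxohexanoic acid
Product: 11 (R)-4-methylhept-6-ynoic acid
Conditions: dimethyl (1-diazo-2-oxopropyl)phosphonate (1.3 equiv), K2CO3 (3 equiv), MeOH, 0 °C → rt, 12 h; 1 M HCl to pH 2
Reagents that add atoms: dimethyl (1-diazo-2-oxopropyl)phosphonate (Ohira–Bestmann reagent), CC(=O)C(=[N+]=[N-])P(=O)(OC)OC
Why: Ohira–Bestmann (Seyferth–Gilbert) homologation turns the aldehyde into the terminal alkyne with one added carbon (C7'); the extra carbonate carries the acid as its carboxylate.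

Step 6
Reactants: 12 acetic acid; 13 (S)-1-bromo-2-methylbutane
Product: 14 (S)-4-methylhexanoic acid
Conditions: LiN(iPr)2 (2.2 equiv per 12), THF/HMPA, 0 °C; add 13; 0 → 45 °C, 16 h; 2 M HCl
Reagents that add atoms: none
Why: Alkylation of the acetic acid dianion (enediolate) by SN2 at the primary bromide; the existing stereocentre is β to the reacting carbon and is not touched.

Step 7
Reactants: 14 (S)-4-methylhexanoic acid
Product: 17 tert-butyl (4S)-2-bromo-4-methylhexanoate (1:1 mixture of C2 epimers), via acid chloride 15 (not isolated), via bromo acid chloride 16 (not isolated)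
Conditions: SOCl2 (neat), 70 °C, 1 h; NBS (1.2 equiv), HBr (cat.), 85 °C, 2 h; evaporate; t-BuOH (3 equiv), pyridine (1.5 equiv), CH2Cl2, 0 °C → rt
Reagents that add atoms: N-bromosuccinimide, O=C1CCC(=O)N1Br; tert-butanol, CC(C)(C)O; thionyl chloride, O=S(Cl)Cl (chlorine only in 15 and 16)
Why: Hell–Volhard–Zelinsky-type α-bromination of the enolisable acid chloride (NBS variant) followed by esterification; the new C2 centre is deliberately left uncontrolled because step 8 erases it.

Step 8
Reactants: 11 (R)-4-methylhept-6-ynoic acid; 17 tert-butyl (4S)-2-bromo-4-methylhexanoate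
Product: 20 (4R,6E,8S,10S)-8-(tert-butoxycarbonyl)-4,10-dimethyldodec-6-enoic acid, via alkenylzirconium 18 (not isolated), via zirconocene carboxylate 19 (not isolated)
Conditions: 11 (1.3 equiv), Cp2Zr(H)Cl (2.05 equiv per 11), THF, rt, 40 min; add to 17 (1.0 equiv), NiCl2·DME (10 mol %), Ph-BOX [2,2'-(propane-2,2-diyl)bis(4-phenyl-4,5-dihydro-1,3-oxazole)] (13 mol %; one antipode, chosen for the 8'S configuration and confirmed in the first run), DME, 10 °C, 24 h; 1 M HCl
Reagents that add atoms: none
Why: Proposed new method: syn-hydrozirconation (the first equivalent of Cp2Zr(H)Cl masks the acid as its zirconocene carboxylate) gives only the (E)-alkenylzirconium, which transmetalates to the bis(oxazoline)-bound nickel; monovalent nickel abstracts bromine from either C2 epimer of 17 to give one planar α-ester radical, and its capture at alkenylnickel followed by reductive elimination from trivalent nickel forms the C7'–C8' bond, with the ligand (not the remote 4S centre) deciding the 8'S configuration and the E geometry retained; the closest known reaction types are the nickel/bis(oxazoline) stereoconvergent coupling of racemic α-bromo ketones with alkenylzirconium reagents and the nickel/diamine stereoconvergent Hiyama alkenylation of racemic α-bromo esters.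

Step 9
Reactants: 20 (4R,6E,8S,10S)-8-(tert-butoxycarbonyl)-4,10-dimethyldodec-6-enoic acid; 5 (R)-6-methyloxane-2,4-dione
Product: 23 (2S,3E,6R)-9-[(6R)-4-hydroxy-6-methyl-2-oxo-5,6-dihydro-2H-pyran-3-yl]-6-methyl-2-[(2S)-2-methylbutyl]-9-oxonon-3-enoic acid (target), via enol ester 21 (not isolated), via tert-butyl ester 22 (not isolated)
Conditions: 5 (1.1 equiv), DCC (1.1 equiv), DMAP (1.2 equiv), CH2Cl2, 0 °C → rt, 24 h; filter; TFA (25 vol %), rt, 3 h
Reagents that add atoms: none
Why: Steglich O-acylation of the enol of 5, then DMAP-mediated 1,3 O→C acyl migration (Fries-type rearrangement via the acylpyridinium/enolate ion pair) to the chelated tricarbonyl, then acidolysis of the tert-butyl ester; none of the four stereocentres is enolised under these conditions.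

## Compound list

1 | methyl (R)-3-hydroxybutanoate | C[C@@H](O)CC(=O)OC | starting material
2 | tert-butyl acetate | CC(=O)OC(C)(C)C | starting material
3 | tert-butyl (R)-5-hydroxy-3-oxohexanoate | C[C@@H](O)CC(=O)CC(=O)OC(C)(C)C | intermediate
4 | (R)-5-hydroxy-3-oxohexanoic acid | C[C@@H](O)CC(=O)CC(=O)O | intermediate
5 | (R)-6-methyloxane-2,4-dione [enol form: (R)-4-hydroxy-6-methyl-5,6-dihydro-2H-pyran-2-one] | C[C@@H]1CC(=O)CC(=O)O1 | intermediate
6 | 4-methylcyclohexanone | CC1CCC(=O)CC1 | starting material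
7 | trimethyl{[(4R)-4-methylcyclohex-1-en-1-yl]oxy}silane | C[Si](C)(C)OC1=CC[C@H](C)CC1 | intermediate
8 | trimethylsilyl (4R)-6-hydroperoxy-6-methoxy-4-methylhexanoate (C6 epimers) | COC(OO)C[C@H](C)CCC(=O)O[Si](C)(C)C | intermediate
9 | trimethylsilyl (R)-4-methyl-6-oxohexanoate | O=CC[C@H](C)CCC(=O)O[Si](C)(C)C | intermediate
10 | (R)-4-methyl-6-oxohexanoic acid | O=CC[C@H](C)CCC(=O)O | intermediate
11 | (R)-4-methylhept-6-ynoic acid | C#CC[C@H](C)CCC(=O)O | intermediate
12 | acetic acid | CC(=O)O | starting material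
13 | (S)-1-bromo-2-methylbutane | CC[C@H](C)CBr | starting material
14 | (S)-4-methylhexanoic acid | CC[C@H](C)CCC(=O)O | intermediate
15 | (S)-4-methylhexanoyl chloride | CC[C@H](C)CCC(Cl)=O | intermediate
16 | (4S)-2-bromo-4-methylhexanoyl chloride (C2 epimers) | CC[C@H](C)CC(Br)C(Cl)=O | intermediate
17 | tert-butyl (4S)-2-bromo-4-methylhexanoate (C2 epimers) | CC[C@H](C)CC(Br)C(=O)OC(C)(C)C | intermediate
18 | chlorobis(cyclopentadienyl)zirconium (4R,6E)-7-[chlorobis(cyclopentadienyl)zirconio]-4-methylhept-6-enoate | Cl[Zr](C1C=CC=C1)(C1C=CC=C1)/C=C/C[C@H](C)CCC(=O)O[Zr](Cl)(C1C=CC=C1)C1C=CC=C1 | intermediate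
19 | chlorobis(cyclopentadienyl)zirconium (4R,6E,8S,10S)-8-(tert-butoxycarbonyl)-4,10-dimethyldodec-6-enoate | CC[C@H](C)C[C@@H](/C=C/C[C@H](C)CCC(=O)O[Zr](Cl)(C1C=CC=C1)C1C=CC=C1)C(=O)OC(C)(C)C | intermediate
20 | (4R,6E,8S,10S)-8-(tert-butoxycarbonyl)-4,10-dimethyldodec-6-enoic acid | CC[C@H](C)C[C@@H](/C=C/C[C@H](C)CCC(=O)O)C(=O)OC(C)(C)C | intermediate
21 | tert-butyl (2S,3E,6R)-6-methyl-2-[(2S)-2-methylbutyl]-9-{[(2R)-2-methyl-6-oxo-3,6-dihydro-2H-pyran-4-yl]oxy}-9-oxonon-3-enoate | CC[C@H](C)C[C@@H](/C=C/C[C@H](C)CCC(=O)OC1=CC(=O)O[C@H](C)C1)C(=O)OC(C)(C)C | intermediate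
22 | tert-butyl (2S,3E,6R)-9-[(6R)-4-hydroxy-6-methyl-2-oxo-5,6-dihydro-2H-pyran-3-yl]-6-methyl-2-[(2S)-2-methylbutyl]-9-oxonon-3-enoate | CC[C@H](C)C[C@@H](/C=C/C[C@H](C)CCC(=O)C1=C(O)C[C@@H](C)OC1=O)C(=O)OC(C)(C)C | intermediate
23 | (2S,3E,6R)-9-[(6R)-4-hydroxy-6-methyl-2-oxo-5,6-dihydro-2H-pyran-3-yl]-6-methyl-2-[(2S)-2-methylbutyl]-9-oxonon-3-enoic acid | CC[C@H](C)C[C@@H](/C=C/C[C@H](C)CCC(=O)C1=C(O)C[C@@H](C)OC1=O)C(=O)O | target

## Step count and risks

Total step count: 9. Longest linear sequence: 5 (steps 3, 4, 5, 8, 9).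

**Step 8 (key coupling).** The level and sense of induction at C8' for a tert-butyl α-bromo ester are untested, and the zirconocene carboxylate may slow the nickel catalyst. The C8' epimers are diastereomers, so the ratio can be read directly by NMR. If control is poor, C8' is set by copper-catalysed asymmetric allylic alkylation instead, and the halves are joined by olefin cross-metathesis. This fallback sets out from 13, 11 and 5 and comes back at 23.
- 13 is converted (Mg, Et2O) into (S)-2-methylbutylmagnesium bromide F1.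
- F1 undergoes SN2' alkylation of commercial methyl (E)-4-bromobut-2-enoate (CuBr·SMe2, Taniaphos-type ferrocenyl diphosphine, CH2Cl2, −75 °C) to give methyl (2S,4S)-2-ethenyl-4-methylhexanoate F2.
- Me3SnOH (1,2-dichloroethane, 80 °C) gives (2S,4S)-2-ethenyl-4-methylhexanoic acid F3 without moving the double bond.
- In parallel, 11 is semi-hydrogenated (H2, Pd/CaCO3 poisoned with Pb(OAc)2, quinoline) to (R)-4-methylhept-6-enoic acid F4.
- F4 is C-acylated onto 5 (DCC, DMAP) to give (6R)-4-hydroxy-6-methyl-3-[(4R)-4-methylhept-6-enoyl]-5,6-dihydro-2H-pyran-2-one F5.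
- Cross-metathesis of F5 with F3 (second-generation Hoveyda–Grubbs catalyst, CH2Cl2, 40 °C) gives 23. F3 also serves as the 8'S reference sample for step 8.

**Step 3 (desymmetrisation).** About 90% ee is the realistic ceiling, and the minor enantiomer becomes a C4' epimer that is hard to remove later. The fallback moves the asymmetric event to a Baeyer–Villiger oxidation; it sets out from 6 and comes back at 11.
- Sc(OTf)3 with a chiral N,N'-dioxide ligand and m-CPBA, or an (R)-selective Baeyer–Villiger monooxygenase, gives (R)-5-methyloxepan-2-one F6.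
- K2CO3 in MeOH gives methyl (R)-6-hydroxy-4-methylhexanoate F7.
- Dess–Martin periodinane gives methyl (R)-4-methyl-6-oxohexanoate F8.
- The Ohira–Bestmann reagent with K2CO3 in MeOH gives methyl (R)-4-methylhept-6-ynoate F9.
- LiOH in THF/H2O returns to the route at 11.

**Step 9 (C-acylation).** The O→C shift can stall at enol ester 21 or give a low yield on this precious late intermediate. The fallback builds the ring onto the chain; it sets out from 20 and 1 and comes back at 22.
- DCC/DMAP coupling of 20 with Meldrum's acid gives tert-butyl (2S,3E,6R)-9-(2,2-dimethyl-4,6-dioxo-1,3-dioxan-5-yl)-6-methyl-2-[(2S)-2-methylbutyl]-9-oxonon-3-enoate F10.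
- Heating F10 with 1 (toluene, 90 °C) gives the β-keto ester 1-tert-butyl 11-[(2R)-4-methoxy-4-oxobutan-2-yl] (2S,3E,6R)-6-methyl-2-[(2S)-2-methylbutyl]-9-oxoundec-3-enedioate F11.
- Dieckmann cyclisation (KOt-Bu, THF, 0 °C, short reaction time to outrun β-elimination) closes the ring to 22, which is cleaved with TFA as in the last stage of step 9.

## Further compounds

F1 | step 8 | (S)-2-methylbutylmagnesium bromide | CC[C@H](C)C[Mg]Br
F2 | step 8 | methyl (2S,4S)-2-ethenyl-4-methylhexanoate | CC[C@H](C)C[C@@H](C=C)C(=O)OC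
F3 | step 8 | (2S,4S)-2-ethenyl-4-methylhexanoic acid | CC[C@H](C)C[C@@H](C=C)C(=O)O
F4 | step 8 | (R)-4-methylhept-6-enoic acid | C=CC[C@H](C)CCC(=O)O
F5 | step 8 | (6R)-4-hydroxy-6-methyl-3-[(4R)-4-methylhept-6-enoyl]-5,6-dihydro-2H-pyran-2-one | C=CC[C@H](C)CCC(=O)C1=C(O)C[C@@H](C)OC1=O
F6 | step 3 | (R)-5-methyloxepan-2-one | O=C1CC[C@@H](C)CCO1
F7 | step 3 | methyl (R)-6-hydroxy-4-methylhexanoate | OCC[C@H](C)CCC(=O)OC
F8 | step 3 | methyl (R)-4-methyl-6-oxohexanoate | O=CC[C@H](C)CCC(=O)OC
F9 | step 3 | methyl (R)-4-methylhept-6-ynoate | C#CC[C@H](C)CCC(=O)OC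
F10 | step 9 | tert-butyl (2S,3E,6R)-9-(2,2-dimethyl-4,6-dioxo-1,3-dioxan-5-yl)-6-methyl-2-[(2S)-2-methylbutyl]-9-oxonon-3-enoate | CC[C@H](C)C[C@@H](/C=C/C[C@H](C)CCC(=O)C1C(=O)OC(C)(C)OC1=O)C(=O)OC(C)(C)C
F11 | step 9 | 1-tert-butyl 11-[(2R)-4-methoxy-4-oxobutan-2-yl] (2S,3E,6R)-6-methyl-2-[(2S)-2-methylbutyl]-9-oxoundec-3-enedioate | CC[C@H](C)C[C@@H](/C=C/C[C@H](C)CCC(=O)CC(=O)O[C@H](C)CC(=O)OC)C(=O)OC(C)(C)C
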